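**Strategy.** Everything rests on the C1–C2 bond of the ten-membered ring (C1–C10). C1 is quaternary and α to the C14 carbonyl of ring A, C2 bears oxygen, so C14/C1/C2 is a β-hydroxy ketone retron. Divalent samarium converts the C1 bromide of 26 into a C1=C14 enolate that adds to the C2 aldehyde: one operation closes the ten-membered ring and builds quaternary C1, the C2 carbinol and the trans ring fusion. The precursor is a butenolide-bearing bromo keto aldehyde; its bromide is placed regiospecifically through a C1=C14 silyl enol ether, because a C14 ketone flanked by the C11=C12 olefin enolises towards C13. Ring A derives from (S)-carvone, C2–C7 from neryl acetate.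

Key step: step 18

Remarks
- Numbering: ten-membered ring C1–C10; ring A C1, C10–C14; butenolide O–C19(=O)–C17=C8–C7; methyls C15 (on C1), C16 (on C5), C18 (on C17), C20 (on C11); α is the face of ring A opposite to C15.
- Assumption: the sense of induction of the chiral chromium complex in step 15 is set by the choice of ligand antipode; the antipode giving 7R is used.
- The configuration of the C1 bromide in 26 is without consequence, since C1 is trigonal in enolate 27; 26 is used as both C1 epimers and its SMILES leaves C1 open.
- 26 is formally the hydrobromide of a phenol (loss of HBr across C1/C10 and tautomerisation would give a 2,4-dimethylphenol), so it is made last, cold and without base.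
- 8 and 9 are carbinol epimer mixtures at C14; both converge in step 7.

Step 1
Reactants: 1 (S)-carvone
Product: 2 carvone trans-epoxide
Conditions: H2O2 (30% aq), NaOH (cat.), MeOH, 0 °C
Reagents that add atoms: hydrogen peroxide (OO)
Why: Weitz–Scheffer nucleophilic epoxidation, in which hydroperoxide adds only to the enone C=C (the isopropenyl group is not electrophilic) and closes the oxirane anti to the ring substituent; both new centres are destroyed in step 2.

Step 2
Reactants: 2 carvone trans-epoxide
Product: 3 aldehyde acid
Conditions: H5IO6, THF/H2O, 0 °C → rt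
Reagents that add atoms: water (O)
Why: Malaprade-type oxidative cleavage, in which periodic acid hydrates the epoxy ketone and cuts the bonds on both sides of the methyl-bearing carbon (lost as acetic acid), so the ring opens to an aldehyde arm (future C1–C14) and an acid arm (future C9–C8) that stay differentiated around the untouched carvone stereocentre (future C10).

Step 3
Reactants: 3 aldehyde acid
Product: 4 aldehyde methyl ester
Conditions: MeI, KHCO3, DMF, rt
Reagents that add atoms: iodomethane (CI)
Why: SN2 O-alkylation of the carboxylate under bicarbonate, mild enough to leave the enolisable aldehyde alone.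

Step 4
Reactants: 4 aldehyde methyl ester; 5 formaldehyde
Product: 6 2-methylidene aldehyde
Conditions: CH2O (37% aq), pyrrolidine (cat.), EtCO2H (cat.), i-PrOH, 45 °C
Reagents that add atoms: none
Why: Amine-catalysed Mannich condensation–elimination (α-methylenation of an aldehyde) at the only α-carbon of the aldehyde, which installs C15 on C1 as a regiochemical marker for step 8; C10 is cross-conjugated and not acidified, so it should not epimerise.

Step 5
Reactants: 6 2-methylidene aldehyde; 7 allyl bromide
Product: 8 dienol ester
Conditions: allyl bromide, Zn, THF/sat. aq NH4Cl, 0 °C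
Reagents that add atoms: none
Why: Barbier allylation, in which allylzinc bromide adds 1,2 to the enal and not to the ester while the aqueous medium protonates the alkoxide at once, so no lactone forms; the new C14 centre arises as a mixture that step 7 erases.

Step 6
Reactants: 8 dienol ester
Product: 9 ring A allylic alcohol
Conditions: second-generation Grubbs catalyst RuCl2(H2IMes)(PCy3)(=CHPh) (3 mol %), CH2Cl2 (5 mM), 40 °C
Reagents that add atoms: none
Why: Ring-closing olefin metathesis between the allyl terminus and the isopropenyl group closes six-membered ring A with the trisubstituted C11=C12 olefin and releases ethylene; the C1 methylidene can only close a three- or four-membered ring and stays.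

Step 7
Reactants: 9 ring A allylic alcohol
Product: 10 exocyclic enone
Conditions: MnO2, CH2Cl2, rt; filtered and used at once
Reagents that add atoms: none
Why: Allylic alcohol oxidation on neutral, heterogeneous MnO2, chosen so that the cross-conjugated β,γ-unsaturated enone is neither moved into conjugation nor aromatised before it is reduced.

Step 8
Reactants: 10 exocyclic enone
Product: 12 silyl enol ether ester, via lithium enolate 11 (not isolated)
Conditions: LiBH(s-Bu)3, THF, −78 °C (10 added to the hydride); then TBSOTf, −78 → 0 °C
Reagents that add atoms: tert-butyldimethylsilyl trifluoromethanesulfonate (CC(C)(C)[Si](C)(C)OS(=O)(=O)C(F)(F)F)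
Why: Conjugate hydride reduction of the s-cis-locked exocyclic enone followed by O-silylation, in which hydride enters at C15 so that the enolate and its silyl ether exist only as the C1=C14 isomer, which deprotonation of a C14 ketone could not give because C13 is the more acidic site.

Step 9
Reactants: 12 silyl enol ether ester; 13 ethyl propionate
Product: 14 β-keto ester
Conditions: EtCO2Et, LiN(i-Pr)2, THF, −78 °C; then 12, −78 → −30 °C; NH4Cl
Reagents that add atoms: none
Why: Crossed Claisen condensation, in which the preformed lithium enolate of ethyl propionate acylates at the unhindered methyl ester to form C8–C17 and the product is held as its enolate until work-up; the silyl enol ether is inert to ester enolates.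

Step 10
Reactants: 14 β-keto ester
Product: 16 (Z)-enol triflate, via sodium enolate 15 (not isolated)
Conditions: NaH, THF, 0 °C; then PhNTf2, 0 °C → rt
Reagents that add atoms: N-phenylbis(trifluoromethanesulfonimide) (O=S(=O)(N(c1ccccc1)S(=O)(=O)C(F)(F)F)C(F)(F)F)
Why: O-Sulfonylation of the sodium-chelated β-keto ester enolate places triflate and ester cis on C8=C17, the geometry needed for lactonisation in step 15, and the mild triflating agent leaves the silyl enol ether alone.

Step 11
Reactants: 17 neryl acetate
Product: 18 terminal epoxide
Conditions: mCPBA, NaHCO3, CH2Cl2, −10 °C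
Reagents that add atoms: 3-chloroperoxybenzoic acid (OOC(=O)c1cccc(Cl)c1)
Why: Prilezhaev epoxidation selects the remote trisubstituted olefin because the allylic acetate deactivates the C5=C6 olefin inductively.

Step 12
Reactants: 18 terminal epoxide
Product: 19 aldehyde acetate
Conditions: H5IO6, THF/H2O, 0 °C
Reagents that add atoms: none
Why: Epoxide hydrolysis and Malaprade glycol cleavage in one flask release acetone and the C2 aldehyde without touching the Z olefin or the acetate.

Step 13
Reactants: 19 aldehyde acetate
Product: 20 Z-diol
Conditions: LiAlH4, Et2O, 0 °C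
Reagents that add atoms: none
Why: Hydride reduction of aldehyde and acetate together gives the diol; the isolated trisubstituted olefin is inert and keeps its Z geometry.

Step 14
Reactants: 20 Z-diol
Product: 21 Z-hydroxy enal
Conditions: MnO2, CH2Cl2, 0 °C → rt; used at once
Reagents that add atoms: none
Why: Chemoselective allylic oxidation, since MnO2 oxidises the allylic but not the saturated primary alcohol under neutral conditions that should preserve the Z enal, which is used without storage to forestall isomerisation or oxa-Michael closure.

Step 15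
Reactants: 16 (Z)-enol triflate; 21 Z-hydroxy enal
Product: 24 butenolide alcohol, via alkenylchromium dichloride 22 (not isolated), via hydroxy ester chromium alkoxide 23 (not isolated)
Conditions: CrCl2 (4 equiv), chiral ligand N-[2-(4-isopropyl-4,5-dihydro-1,3-oxazol-2-yl)-6-methylphenyl]methanesulfonamide (antipode that gives 7R), Et3N, NiCl2 (2 mol %), THF, rt
Reagents that add atoms: none
Why: Asymmetric Nozaki–Hiyama–Kishi coupling, in which zerovalent nickel inserts into the C8–OTf bond with retention, transmetalation gives a trivalent alkenylchromium that adds 1,2 to the enal inside the chiral sulfonamide complex (catalyst control of C7), and the cis γ-alkoxy ester lactonises to the butenolide; organochromium reagents tolerate the silyl enol ether and the free primary alcohol.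

Step 16
Reactants: 24 butenolide alcohol
Product: 25 silyl enol ether aldehyde
Conditions: Dess–Martin periodinane, NaHCO3, CH2Cl2, 0 °C
Reagents that add atoms: none
Why: Dess–Martin oxidation of the primary alcohol under bicarbonate buffer gives the C2 aldehyde without acid or base that could cleave the silyl enol ether or epimerise C7 of the butenolide.

Step 17
Reactants: 25 silyl enol ether aldehyde
Product: 26 bromo keto aldehyde
Conditions: NBS, NaHCO3, THF, −78 °C; used at once
Reagents that add atoms: N-bromosuccinimide (O=C1CCC(=O)N1Br)
Why: Electrophilic α-bromination of a silyl enol ether delivers bromine only to C1, since the C1=C14 enol ether is far more nucleophilic than the other olefins, and gives the tertiary α-bromo ketone without any base.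

Step 18
Reactants: 26 bromo keto aldehyde
Product: 29 ten-membered ring hydroxy ketone, via samarium enolate 27 (not isolated), via samarium aldolate 28 (not isolated)
Conditions: SmI2 (2.2 equiv), THF, −78 °C, slow addition of 26 (final 2 mM); pH 7 buffer at −78 °C
Reagents that add atoms: none
Why: Divalent samarium cleaves the C1–Br bond of 26 by two single-electron transfers and gives the trivalent samarium enolate 27 only at C1=C14, which adds to the tethered C2 aldehyde through a samarium-bridged six-membered chair to give aldolate 28 (intramolecular samarium Reformatsky reaction). The closest known reaction type is the SmI2-promoted Reformatsky closure of medium and large rings from ω-formyl α-halo carbonyl compounds. The ten-membered ring closes in the 10-(enolexo)-exo-trig mode, with the enolate C=C and the aldehyde C=O both outside the new ring. C1 is controlled by C10, whose C9 arm stands perpendicular to the flat enolate ring to avoid allylic strain with C15 and C20, so the aldehyde should bond to the opposite face and give the trans ring fusion; C2 is controlled by the chelated chair, in which the ring-bound enolate (C10 trans to oxygen) and an equatorial C3 chain place the carbinol oxygen syn to C15. The step needs reduction of the α-bromo ketone in preference to aldehyde, butenolide and olefins, and ring closure in preference to enolate protonation or intermolecular aldol, which the very fast C–Br reduction at −78 °C, the absence of HMPA and proton donors, and high dilution should secure. Quenching the aldolate cold avoids retro-aldol cleavage, and the quaternary C1 rules out dehydration.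

Step 19
Reactants: 29 ten-membered ring hydroxy ketone; 30 propanal
Product: 32 C2 propionate C14 alcohol, via hemiacetal 31 (not isolated)
Conditions: EtCHO (8 equiv), SmI2 (0.3 equiv), THF, −10 °C
Reagents that add atoms: none
Why: Evans–Tishchenko reduction, in which the C2 hydroxyl forms a hemiacetal with propanal on trivalent samarium and passes its hydride intramolecularly to C14 through a chair, giving the 1,3-anti diol monoester, that is the 14α alcohol trans to C15 with the propionate already on C2.

Step 20
Reactants: 32 C2 propionate C14 alcohol; 33 acetic anhydride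
Product: 34 target
Conditions: Ac2O, DMAP, pyridine, CH2Cl2, 0 °C → rt
Reagents that add atoms: none
Why: DMAP-catalysed acylation of the hindered C14 alcohol, which should be fast compared with 1,3-migration of the C2 propionate.

Compound list
1 | (S)-(+)-carvone, (5S)-2-methyl-5-(prop-1-en-2-yl)cyclohex-2-en-1-one | CC(=C)[C@H]1CC=C(C)C(=O)C1 | starting material
2 | (1S,4S,6S)-1-methyl-4-(prop-1-en-2-yl)-7-oxabicyclo[4.1.0]heptan-2-one, oxirane trans to isopropenyl | CC(=C)[C@H]1C[C@@H]2O[C@]2(C)C(=O)C1 | intermediate
3 | (3S)-5-oxo-3-(prop-1-en-2-yl)pentanoic acid | OC(=O)C[C@@H](C(C)=C)CC=O | intermediate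
4 | methyl (3S)-5-oxo-3-(prop-1-en-2-yl)pentanoate | COC(=O)C[C@@H](C(C)=C)CC=O | intermediate
5 | formaldehyde | C=O | starting material
6 | methyl (3S)-4-formyl-3-(prop-1-en-2-yl)pent-4-enoate | COC(=O)C[C@@H](C(C)=C)C(=C)C=O | intermediate
7 | allyl bromide, 3-bromoprop-1-ene | C=CCBr | starting material
8 | methyl (3S)-5-hydroxy-4-methylidene-3-(prop-1-en-2-yl)oct-7-enoate, both epimers at the carbinol (C14) | COC(=O)C[C@@H](C(C)=C)C(=C)C(O)CC=C | intermediate
9 | methyl 2-[(1S)-5-hydroxy-2-methyl-6-methylidenecyclohex-2-en-1-yl]acetate, both carbinol epimers | COC(=O)C[C@H]1C(C)=CCC(O)C1=C | intermediate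
10 | methyl 2-[(1S)-2-methyl-6-methylidene-5-oxocyclohex-2-en-1-yl]acetate | COC(=O)C[C@H]1C(C)=CCC(=O)C1=C | intermediate
11 | lithium C1=C14 enolate from 10 (not isolated) | COC(=O)C[C@H]1C(C)=CCC(O[Li])=C1C | intermediate
12 | methyl 2-[(1S)-5-(tert-butyldimethylsilyloxy)-2,6-dimethylcyclohexa-2,5-dien-1-yl]acetate | COC(=O)C[C@H]1C(C)=CCC(O[Si](C)(C)C(C)(C)C)=C1C | intermediate
13 | ethyl propionate | CCC(=O)OCC | starting material
14 | ethyl 4-[(1S)-5-(tert-butyldimethylsilyloxy)-2,6-dimethylcyclohexa-2,5-dien-1-yl]-2-methyl-3-oxobutanoate, both C2 epimers | CCOC(=O)C(C)C(=O)C[C@H]1C(C)=CCC(O[Si](C)(C)C(C)(C)C)=C1C | intermediate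
15 | sodium (Z)-enolate of 14 (not isolated) | CCOC(=O)/C(C)=C(\O[Na])C[C@H]1C(C)=CCC(O[Si](C)(C)C(C)(C)C)=C1C | intermediate
16 | ethyl (2Z)-4-[(1S)-5-(tert-butyldimethylsilyloxy)-2,6-dimethylcyclohexa-2,5-dien-1-yl]-2-methyl-3-(trifluoromethylsulfonyloxy)but-2-enoate | CCOC(=O)/C(C)=C(\OS(=O)(=O)C(F)(F)F)C[C@H]1C(C)=CCC(O[Si](C)(C)C(C)(C)C)=C1C | intermediate
17 | neryl acetate, (2Z)-3,7-dimethylocta-2,6-dien-1-yl acetate | CC(C)=CCC/C(C)=C\COC(C)=O | starting material
18 | (2Z)-5-(3,3-dimethyloxiran-2-yl)-3-methylpent-2-en-1-yl acetate, racemic at the oxirane | CC1(C)OC1CC/C(C)=C\COC(C)=O | intermediate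
19 | (2Z)-3-methyl-6-oxohex-2-en-1-yl acetate | O=CCC/C(C)=C\COC(C)=O | intermediate
20 | (2Z)-3-methylhex-2-ene-1,6-diol | OCCC/C(C)=C\CO | intermediate
21 | (2Z)-6-hydroxy-3-methylhex-2-enal | OCCC/C(C)=C\C=O | intermediate
22 | alkenylchromium dichloride from 16, chromium on C8 cis to the ester (not isolated) | CCOC(=O)/C(C)=C(\[Cr](Cl)Cl)C[C@H]1C(C)=CCC(O[Si](C)(C)C(C)(C)C)=C1C | intermediate
23 | ethyl (2Z,4R,5Z)-3-{[(1S)-5-(tert-butyldimethylsilyloxy)-2,6-dimethylcyclohexa-2,5-dien-1-yl]methyl}-4,9-dihydroxy-2,6-dimethylnona-2,5-dienoate, formed as its chromium alkoxide (not isolated) | CCOC(=O)/C(C)=C(\[C@H](O)/C=C(/C)CCCO)C[C@H]1C(C)=CCC(O[Si](C)(C)C(C)(C)C)=C1C | intermediate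
24 | (5R)-5-[(1Z)-5-hydroxy-2-methylpent-1-en-1-yl]-3-methyl-4-{[(1S)-5-(tert-butyldimethylsilyloxy)-2,6-dimethylcyclohexa-2,5-dien-1-yl]methyl}furan-2(5H)-one (7R,10S) | OCCC/C(C)=C\[C@H]1OC(=O)C(C)=C1C[C@H]1C(C)=CCC(O[Si](C)(C)C(C)(C)C)=C1C | intermediate
25 | (4Z)-4-methyl-5-[(2R)-4-methyl-5-oxo-3-{[(1S)-5-(tert-butyldimethylsilyloxy)-2,6-dimethylcyclohexa-2,5-dien-1-yl]methyl}-2,5-dihydrofuran-2-yl]pent-4-enal | O=CCC/C(C)=C\[C@H]1OC(=O)C(C)=C1C[C@H]1C(C)=CCC(O[Si](C)(C)C(C)(C)C)=C1C | intermediate
26 | (4Z)-5-[(2R)-3-{[(1S)-6-bromo-2,6-dimethyl-5-oxocyclohex-2-en-1-yl]methyl}-4-methyl-5-oxo-2,5-dihydrofuran-2-yl]-4-methylpent-4-enal, both epimers at the bromine-bearing C1 | O=CCC/C(C)=C\[C@H]1OC(=O)C(C)=C1C[C@H]1C(C)=CCC(=O)C1(C)Br | intermediate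
27 | trivalent samarium C1=C14 enolate of the debrominated keto aldehyde (not isolated) | O=CCC/C(C)=C\[C@H]1OC(=O)C(C)=C1C[C@H]1C(C)=CCC(O[Sm](I)I)=C1C | intermediate
28 | samarium alkoxide of 29 at C2–O (not isolated) | I[Sm](I)O[C@H]1CC/C(C)=C\[C@H]2OC(=O)C(C)=C2C[C@H]2C(C)=CCC(=O)[C@]12C | intermediate
29 | tricyclic hydroxy ketone (1S,2S,5Z,7R,10S): C2 hydroxyl, C14 ketone, trans-fused six- and ten-membered rings, butenolide at C7/C8 | O[C@H]1CC/C(C)=C\[C@H]2OC(=O)C(C)=C2C[C@H]2C(C)=CCC(=O)[C@]12C | intermediate
30 | propanal | CCC=O | starting material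
31 | C2–O hemiacetal of 29 with propanal, samarium-bound (not isolated) | CCC(O)O[C@H]1CC/C(C)=C\[C@H]2OC(=O)C(C)=C2C[C@H]2C(C)=CCC(=O)[C@]12C | intermediate
32 | C2 propionate with free 14α-hydroxyl (14S, anti to C2–O, trans to C15); other centres as in 34 | CCC(=O)O[C@H]1CC/C(C)=C\[C@H]2OC(=O)C(C)=C2C[C@H]2C(C)=CC[C@H](O)[C@]12C | intermediate
33 | acetic anhydride | CC(=O)OC(C)=O | starting material
34 | CNP0112230.1, (1S,2S,5Z,7R,10S,14S)-14-acetoxy-2-propanoyloxy tricyclic butenolide | CCC(=O)O[C@H]1CC/C(C)=C\[C@H]2OC(=O)C(C)=C2C[C@H]2C(C)=CC[C@H](OC(C)=O)[C@]12C | target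

Total steps: 20. Longest linear sequence: 16 steps (steps 1–10 and 15–20 from (S)-carvone); aldehyde 21 takes 4 steps (11–14) from neryl acetate.

Steps most likely to fail

1. Step 18. The aldehyde may bond to the enolate face syn to the C9 arm (cis ring fusion). The samarium enolate may also be protonated before the slow ten-membered closure, giving debrominated ketone, or the aldolate may revert by retro-aldol during work-up. Fallback: set out from 25 and close the same C1–C2 bond by an intramolecular Mukaiyama aldol reaction (BF3·OEt2, CH2Cl2, −78 °C, slow addition). The silyl enol ether attacks the Lewis-acid-activated aldehyde through an open transition state and no free enolate is formed. The silyl group leaves as the fluorosilane and aqueous work-up returns the route at 29. No new compound arises (F0).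

2. Step 15. Facial control at C7 by the chiral chromium complex may be poor with a tetrasubstituted alkenyl nucleophile, and the Z enal may isomerise to E before it is consumed. Fallback: set C7 by reagent-controlled reduction of a ketone, setting out from 12.
   - Crossed Claisen condensation with the lithium enolate of tert-butyl propionate gives the tert-butyl keto ester F1.
   - NaH/PhNTf2 gives the (Z)-enol triflate F2.
   - Ligand-free CrCl2/NiCl2 coupling with 21 gives the open-chain hydroxy ester F3 as both C7 epimers, since the tert-butyl ester resists lactonisation.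
   - MnO2 oxidises only the doubly allylic C7 carbinol to the dienone F4.
   - Corey–Bakshi–Shibata reduction (oxazaborolidine antipode chosen for 7R) gives the single 7R alcohol F5.
   - Warming with a trace of pyridinium p-toluenesulfonate closes the lactone with loss of tert-butanol and returns the route at 24.

3. Step 8 (with step 7). Enone 10 may slip into conjugation and on to the phenol before it is reduced, or the lithium enolate may equilibrate to the C13 dienolate before silylation. Fallback: avoid the enone, setting out from 9. Silylation (TBSCl, imidazole, DMF) gives the allyl silyl ether F6. [Ir(cod)(PMePh2)2]PF6 (activated with H2, THF, rt) then shifts the C14 hydrogen to C15, the known isomerisation of an allyl silyl ether to a silyl enol ether, and returns the route at 12.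

Further compounds
F0 | step 18 | none | none
F1 | step 15 | tert-butyl 4-[(1S)-5-(tert-butyldimethylsilyloxy)-2,6-dimethylcyclohexa-2,5-dien-1-yl]-2-methyl-3-oxobutanoate, both C2 epimers | CC(C)(C)OC(=O)C(C)C(=O)C[C@H]1C(C)=CCC(O[Si](C)(C)C(C)(C)C)=C1C
F2 | step 15 | tert-butyl (2Z)-4-[(1S)-5-(tert-butyldimethylsilyloxy)-2,6-dimethylcyclohexa-2,5-dien-1-yl]-2-methyl-3-(trifluoromethylsulfonyloxy)but-2-enoate | CC(C)(C)OC(=O)/C(C)=C(\OS(=O)(=O)C(F)(F)F)C[C@H]1C(C)=CCC(O[Si](C)(C)C(C)(C)C)=C1C
F3 | step 15 | tert-butyl (2Z,5Z)-3-{[(1S)-5-(tert-butyldimethylsilyloxy)-2,6-dimethylcyclohexa-2,5-dien-1-yl]methyl}-4,9-dihydroxy-2,6-dimethylnona-2,5-dienoate, both C4 (= C7) epimers | CC(C)(C)OC(=O)/C(C)=C(\C(O)/C=C(/C)CCCO)C[C@H]1C(C)=CCC(O[Si](C)(C)C(C)(C)C)=C1C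
F4 | step 15 | tert-butyl (2Z,5Z)-3-{[(1S)-5-(tert-butyldimethylsilyloxy)-2,6-dimethylcyclohexa-2,5-dien-1-yl]methyl}-9-hydroxy-2,6-dimethyl-4-oxonona-2,5-dienoate | CC(C)(C)OC(=O)/C(C)=C(\C(=O)/C=C(/C)CCCO)C[C@H]1C(C)=CCC(O[Si](C)(C)C(C)(C)C)=C1C
F5 | step 15 | tert-butyl (2Z,4R,5Z)-3-{[(1S)-5-(tert-butyldimethylsilyloxy)-2,6-dimethylcyclohexa-2,5-dien-1-yl]methyl}-4,9-dihydroxy-2,6-dimethylnona-2,5-dienoate | CC(C)(C)OC(=O)/C(C)=C(\[C@H](O)/C=C(/C)CCCO)C[C@H]1C(C)=CCC(O[Si](C)(C)C(C)(C)C)=C1C
F6 | step 8 | methyl 2-[(1S)-5-(tert-butyldimethylsilyloxy)-2-methyl-6-methylidenecyclohex-2-en-1-yl]acetate, both silyloxy epimers | COC(=O)C[C@H]1C(C)=CCC(O[Si](C)(C)C(C)(C)C)C1=C
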